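## The problem

Coelenterazine (14) is an imidazo[1,2-a]pyrazin-3(7H)-one. A five-membered imidazolone (N1, C2, C3, N4, C8a) and a six-membered dihydropyrazine (N4, C5, C6, N7, C8, C8a) share the N4–C8a bond. C2 carries a 4-hydroxybenzyl group, C6 a 4-hydroxyphenyl group and C8 a benzyl group.

The target has no stereocenter. Any sp3 centre used on the way is therefore transient: it controls nothing that survives, and its configuration need not be defended.

The real difficulty is sensitivity. The electron-rich, cross-conjugated core reacts with oxygen, fastest in basic aprotic media, and oxidants can carry it on to the 2-arylidene (dehydro) compound. The two free phenols add to this. The core should therefore be completed last, without base, under argon, and with masking groups that fall to mild acid.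

Only three ring bonds are C–C bonds (C2–C3, C5–C6, C8–C8a), and each is the Cα–C bond of a 2-amino carbonyl unit. N7–C8–C8a is phenylalanine, N1–C2–C3 is tyrosine, and N4–C5–C6 is a 2-amino-1-arylethanone. The bicycle is thus a tripeptide-like chain folded twice.

The fold that makes the key step possible is N4–C8a. It joins the amide nitrogen of the tyrosine amide to the carbonyl carbon of the preceding phenylalanine, five atoms apart, which is the geometry of a peptide cyclodehydration to an imidazol-5(4H)-one. A chain built from amino acids arrives two hydrogens above the target, so one controlled dehydrogenation at the end is the price.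

## Retrosynthesis

**14 ⇒ 13.** No skeletal bond is cut; two hydrogens are put back to give the 2,5,8-trihydro compound 13. This placement is preferred over building the unsaturation into the chain as a dehydroamino acid, which would lengthen the chain synthesis and send a reactive enamide through the key step. Compound 13 is reachable by condensation chemistry alone. The forward step must be a single dehydrogenation, controlled by stoichiometry under argon, that stops at 14.

**13 ⇒ 12 ⇒ 11.** The C6=N7 imine is cut, giving amino ketone 12 and, with both functions masked, imidazolone 11. The amine and the ketone sit 1,6 to each other on a chain already held by the imidazolone, so closure is a six-membered intramolecular condensation. The neighbouring cut at N4–C5 would require alkylating an ambident imidazolone with a phenacyl halide, which is less attractive. The tert-butyl carbamate and the cyclic ketal of 11 fall to the same aqueous acid. The forward step must unmask both groups and close the ring without hydrolysing the acyl amidine of the imidazolone.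

**11 ⇒ 9.** The key cut is N4–C8a. It opens the imidazolone to the linear diamide 9, an ordinary protected dipeptide amide that already holds every atom of 14. Cutting N1–C8a instead would demand an imidate of phenylalanine, and cutting C3–N4 a lactamisation of an amidino acid; both leave the peptide manifold. The forward step must make the amide nitrogen N4 add to the neighbouring amide carbonyl C8a and remove the elements of water, while the carbamate carbonyl and the masked ketone stay out of the reaction.

**9 ⇒ 4 + 8.** The C3–N4 amide is cut into dipeptide acid 4 and amino ketal 8, two fragments of similar size. A stepwise build from the C-terminus would make the route more linear and would require a second nitrogen protecting group on the tyrosine. The forward coupling must tolerate two free phenols and the acid-labile ketal; epimerisation at the activated tyrosine carbon is of no consequence.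

**4 ⇒ 3 ⇒ 1 + 2.** The phenylalanine–tyrosine amide is cut to the two commercial amino acid derivatives 1 and 2, with methyl ester 3 in between. The urethane-protected acid 1 couples without risk, and 3 is kept as an isolated compound because it is the only intermediate with a single amide carbonyl (useful if the key step needs a stronger electrophile).

**8 ⇒ 7 ⇒ 6 ⇒ 5.** These are functional-group operations on commercial amino ketone salt 5. The ketone is ketalised before the peptide is attached, so that the tert-butyl carbamate never sees the ketalisation acid and no acylamino ketone is exposed to dehydrating conditions. The nitrogen must be capped first (6), because the free α-amino ketone self-condenses and its salt resists ketalisation. A benzyl carbamate is chosen since it leaves by neutral hydrogenolysis with the ketal (7) untouched.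

## Roads not taken

**Alternative 1:** The cut is N7–C8 together with C8–C8a. In the forward step the primary amine A2 condenses with phenylacetaldehyde A3 to an iminium ion, which the imidazole carbon C8a attacks to close the six-membered ring as the cis-tetrahydro compound A1.
- Merits: a C–C bond and a ring form in one operation, and the C8 substituent arrives late, which would suit analogue work better than the chosen plan.
- Weak points: the only free imidazole carbon lies between two nitrogens and is the least nucleophilic position of the ring toward iminium ions. The imine of A3 tautomerises readily to a conjugated enamine. A1 still needs the loss of four hydrogens and three benzyl ethers, on a core that tolerates neither oxidants nor hydrogenation well. Two stereocentres are made only to be destroyed.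
- Comparison: the chosen plan needs one dehydrogenation instead of two and no deprotection after the core exists.

**Alternative 2:** The cut is N1=C8a. A phosphine converts the α-azido N-acyl pyrazinone A5 into an iminophosphorane, which attacks the pyrazinone carbonyl C8a intramolecularly and expels a phosphine oxide to give the bis(aryl acetate) A4.
- Merits: the pyrazine half is aromatic from the start, so A4 is formed at the oxidation level of 14 under neutral conditions. In this respect the road is better than the chosen plan, which ends with an oxidant acting on sensitive material.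
- Weak points: A5 requires N-acylation of an ambident pyrazinone, and such N-acyl lactams are acyl donors that transfer the acyl group to any nucleophile. Its α-hydrogen is flanked by an azide and an activated acyl group, so loss of nitrogen or ketene formation threatens. Two aryl acetates must be removed from A4 after the fragile core is present.
- Comparison: against the redox advantage, the chosen plan offers stable, crystalline peptide-type intermediates made by routine amide couplings, and an end game triggered only by acid.

**Alternative 3:** The cuts are N1–C2, C2–C3 and C3–N4. Coelenteramine A7, 4-hydroxyphenylacetaldehyde A8 and tert-butyl isocyanide A9 combine under Lewis acid catalysis to give the 3-(tert-butylamino)imidazo[1,2-a]pyrazine A6.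
- Merits: three bonds and the imidazole ring form in one step at the aromatic oxidation level. In step count to the bicyclic skeleton this road beats the chosen plan clearly.
- Weak points: A6 carries nitrogen where 14 carries oxygen. Turning a 3-amino group on this electron-rich heteroaromatic into the 3-oxo function means dealkylation followed by a hydrolytic C–N to C–O exchange, for which no mild method fits the free phenols and the core. A8 self-condenses easily, enolisable aliphatic aldehydes and 2-aminopyrazines are poor partners in this condensation, and A7 itself costs several steps.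
- Comparison: the chosen plan takes the C3 carbonyl directly from the tyrosine carboxyl group and needs no heteroatom exchange.

Key step: step 7

Assumption: both sp3 centres of the chain are erased in the last two steps, so epimerisation along the route is tolerated; compounds are drawn with the L-derived configuration where it is expected to persist, and without a descriptor where it is not.

## Route

Step 1
Reactants: 1 N-(tert-butoxycarbonyl)-L-phenylalanine; 2 L-tyrosine methyl ester (free base)
Product: 3 methyl N-(tert-butoxycarbonyl)-L-phenylalanyl-L-tyrosinate
Conditions: EDC·HCl (1.1 equiv), HOBt (1.1 equiv), CH2Cl2/DMF, 0 °C → rt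
Reagents that add atoms: none
Why: Carbodiimide/HOBt peptide coupling of a urethane-protected acid, which does not racemise; the amine outruns the free phenol, and any aryl ester formed would itself acylate the amine.

Step 2
Reactants: 3 methyl N-(tert-butoxycarbonyl)-L-phenylalanyl-L-tyrosinate
Product: 4 N-(tert-butoxycarbonyl)-L-phenylalanyl-L-tyrosine
Conditions: LiOH·H2O (2.5 equiv), THF/H2O (3:1), 0 °C; then 1 M HCl to pH 3
Reagents that add atoms: water (delivered as hydroxide by LiOH), O
Why: Saponification of a methyl ester; the tert-butyl carbamate and the amide are stable to cold aqueous hydroxide, and the phenoxide formed in passing is reprotonated on acidification.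

Step 3
Reactants: 5 2-amino-1-(4-hydroxyphenyl)ethan-1-one hydrochloride
Product: 6 benzyl N-[2-(4-hydroxyphenyl)-2-oxoethyl]carbamate
Conditions: Cbz-OSu (1.05 equiv), NaHCO3 (2.2 equiv), THF/H2O (1:1), 0 °C → rt
Reagents that add atoms: N-(benzyloxycarbonyloxy)succinimide, O=C(OCc1ccccc1)ON1C(=O)CCC1=O
Why: Schotten–Baumann-type N-acylation; the α-amino ketone is trapped as it is released from its salt, which prevents self-condensation, and the succinimidyl carbonate acylates the amine in preference to the acidic phenol.

Step 4
Reactants: 6 benzyl N-[2-(4-hydroxyphenyl)-2-oxoethyl]carbamate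
Product: 7 benzyl N-{[2-(4-hydroxyphenyl)-1,3-dioxolan-2-yl]methyl}carbamate
Conditions: HOCH2CH2OH (5 equiv), TsOH·H2O (5 mol %), toluene, reflux, Dean–Stark; Et3N quench
Reagents that add atoms: ethylene glycol, OCCO
Why: Acid-catalysed ketalisation driven by azeotropic removal of water, a standard operation on N-benzyloxycarbonyl α-amino ketones; the base quench protects the acid-labile 4-hydroxyphenyl ketal during isolation.

Step 5
Reactants: 7 benzyl N-{[2-(4-hydroxyphenyl)-1,3-dioxolan-2-yl]methyl}carbamate
Product: 8 4-[2-(aminomethyl)-1,3-dioxolan-2-yl]phenol
Conditions: H2 (1 atm), 10% Pd/C, MeOH, rt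
Reagents that add atoms: none
Why: Hydrogenolysis of a benzyl carbamate under neutral conditions; the dioxolane and the phenol are untouched, and the masked ketone cannot condense with the liberated amine.

Step 6
Reactants: 4 N-(tert-butoxycarbonyl)-L-phenylalanyl-L-tyrosine; 8 4-[2-(aminomethyl)-1,3-dioxolan-2-yl]phenol
Product: 9 N-(tert-butoxycarbonyl)-L-phenylalanyl-L-tyrosine N-{[2-(4-hydroxyphenyl)-1,3-dioxolan-2-yl]methyl}amide
Conditions: EDC·HCl (1.2 equiv), HOBt (1.2 equiv), DMF, 0 °C → rt
Reagents that add atoms: none
Why: Carbodiimide/HOBt segment coupling with an unhindered primary amine; the ketal survives the weakly acidic additive, the phenols need no protection, and epimerisation of the activated tyrosine residue is harmless here.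

Step 7
Reactants: 9 N-(tert-butoxycarbonyl)-L-phenylalanyl-L-tyrosine N-{[2-(4-hydroxyphenyl)-1,3-dioxolan-2-yl]methyl}amide
Product: 11 tert-butyl N-[(1S)-1-{4-(4-hydroxybenzyl)-1-{[2-(4-hydroxyphenyl)-1,3-dioxolan-2-yl]methyl}-5-oxo-4,5-dihydro-1H-imidazol-2-yl}-2-phenylethyl]carbamate (epimer mixture at C4 of the imidazolone), via bis(trimethylsilyl) aryl ether 10 (not isolated)
Conditions: HMDS (10 equiv), TMSCl (0.2 equiv), pyridine, 110 °C, Ar; then MeOH, rt
Reagents that add atoms: none
Why: Silylative cyclodehydration of an N-acyl α-amino amide to an imidazol-5(4H)-one, the reaction type used for chromophore models of fluorescent proteins. HMDS caps both phenols and converts the C-terminal amide into its O-silyl imidate, which makes N4 an imine-type nitrogen with a free lone pair. N4 then adds to the phenylalanine carbonyl carbon C8a in a 5-exo-trig closure onto the C=O bond; attack on an O-silyl imidate of that carbonyl would be 5-endo-trig, so the carbonyl itself is taken as the acceptor. The carbinolamine is silylated on oxygen and loses trimethylsilanol, captured as hexamethyldisiloxane, to give the C8a=N1 amidine, and methanol then cleaves the aryl silyl ethers of 10. No stereocentre is created. The tyrosine-derived C4–H is azlactone-like and is expected to epimerise through the 5-silyloxyimidazole, so 11 is carried on as a C4 epimer mixture, which is harmless because both sp3 centres disappear later. The selectivity needed is N4 onto C8a in preference to N1 onto the carbamate carbonyl (hydantoin), the phenylalanine carbonyl oxygen onto C3 (5-aminooxazole) and any reaction at the ketone carbon. The poor electrophilicity of the tert-butyl carbamate, the absence of an electrophilic dehydrating agent that would activate C3, and the dioxolane secure these in turn.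

Step 8
Reactants: 11 tert-butyl N-[(1S)-1-{4-(4-hydroxybenzyl)-1-{[2-(4-hydroxyphenyl)-1,3-dioxolan-2-yl]methyl}-5-oxo-4,5-dihydro-1H-imidazol-2-yl}-2-phenylethyl]carbamate
Product: 13 8-benzyl-2-(4-hydroxybenzyl)-6-(4-hydroxyphenyl)-5,8-dihydroimidazo[1,2-a]pyrazin-3(2H)-one (stereoisomer/tautomer mixture, used crude under argon), via aminoketone hydrochloride 12 (not isolated)
Conditions: 4 M HCl in dioxane, H2O (10 equiv), 0 °C → rt; concentrate; NaOAc, degassed MeOH, rt, Ar
Reagents that add atoms: none
Why: Acidolysis of the tert-butyl carbamate and hydrolysis of the 4-hydroxyphenyl ketal unmask N7 and the C6 ketone 1,6 to each other, and buffering releases the amine for a 6-exo-trig imine condensation that closes the pyrazine ring. HCl is preferred to neat trifluoroacetic acid because chloride and water intercept the tert-butyl cation before it alkylates the phenols.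

Step 9
Reactants: 13 8-benzyl-2-(4-hydroxybenzyl)-6-(4-hydroxyphenyl)-5,8-dihydroimidazo[1,2-a]pyrazin-3(2H)-one
Product: 14 coelenterazine, 8-benzyl-2-(4-hydroxybenzyl)-6-(4-hydroxyphenyl)imidazo[1,2-a]pyrazin-3(7H)-one
Conditions: DDQ (1.0 equiv), degassed THF, −20 → 0 °C, Ar; product precipitated from MeOH containing a trace of HCl
Reagents that add atoms: none
Why: Quinone dehydrogenation of a dihydropyrazine by hydride abstraction from the doubly activated C8–H (or its enamine tautomer) and proton loss, after which the product settles as the conjugated 7H tautomer. The dihydropyrazine is a much better hydride donor than 14 or the phenols, so one equivalent at low temperature should stop at 14.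

## Compound list

1 | N-(tert-butoxycarbonyl)-L-phenylalanine | CC(C)(C)OC(=O)N[C@@H](Cc1ccccc1)C(=O)O | starting material
2 | L-tyrosine methyl ester | COC(=O)[C@@H](N)Cc1ccc(O)cc1 | starting material
3 | methyl N-(tert-butoxycarbonyl)-L-phenylalanyl-L-tyrosinate | CC(C)(C)OC(=O)N[C@@H](Cc1ccccc1)C(=O)N[C@@H](Cc1ccc(O)cc1)C(=O)OC | intermediate
4 | N-(tert-butoxycarbonyl)-L-phenylalanyl-L-tyrosine | CC(C)(C)OC(=O)N[C@@H](Cc1ccccc1)C(=O)N[C@@H](Cc1ccc(O)cc1)C(=O)O | intermediate
5 | 2-amino-1-(4-hydroxyphenyl)ethan-1-one hydrochloride | Cl.NCC(=O)c1ccc(O)cc1 | starting material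
6 | benzyl N-[2-(4-hydroxyphenyl)-2-oxoethyl]carbamate | O=C(NCC(=O)c1ccc(O)cc1)OCc1ccccc1 | intermediate
7 | benzyl N-{[2-(4-hydroxyphenyl)-1,3-dioxolan-2-yl]methyl}carbamate | O=C(NCC1(c2ccc(O)cc2)OCCO1)OCc1ccccc1 | intermediate
8 | 4-[2-(aminomethyl)-1,3-dioxolan-2-yl]phenol | NCC1(c2ccc(O)cc2)OCCO1 | intermediate
9 | N-(tert-butoxycarbonyl)-L-phenylalanyl-L-tyrosine N-{[2-(4-hydroxyphenyl)-1,3-dioxolan-2-yl]methyl}amide | CC(C)(C)OC(=O)N[C@@H](Cc1ccccc1)C(=O)N[C@@H](Cc1ccc(O)cc1)C(=O)NCC1(c2ccc(O)cc2)OCCO1 | intermediate
10 | bis(O-trimethylsilyl) aryl ether of 11 (formed in the flask, not isolated) | CC(C)(C)OC(=O)N[C@@H](Cc1ccccc1)C1=NC(Cc2ccc(O[Si](C)(C)C)cc2)C(=O)N1CC1(c2ccc(O[Si](C)(C)C)cc2)OCCO1 | intermediate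
11 | tert-butyl N-[(1S)-1-{4-(4-hydroxybenzyl)-1-{[2-(4-hydroxyphenyl)-1,3-dioxolan-2-yl]methyl}-5-oxo-4,5-dihydro-1H-imidazol-2-yl}-2-phenylethyl]carbamate (C4 epimer mixture, C4 drawn without descriptor) | CC(C)(C)OC(=O)N[C@@H](Cc1ccccc1)C1=NC(Cc2ccc(O)cc2)C(=O)N1CC1(c2ccc(O)cc2)OCCO1 | intermediate
12 | 2-[(1S)-1-amino-2-phenylethyl]-4-(4-hydroxybenzyl)-1-[2-(4-hydroxyphenyl)-2-oxoethyl]-1H-imidazol-5(4H)-one (present as its hydrochloride, not isolated; neutral form drawn) | N[C@@H](Cc1ccccc1)C1=NC(Cc2ccc(O)cc2)C(=O)N1CC(=O)c1ccc(O)cc1 | intermediate
13 | 8-benzyl-2-(4-hydroxybenzyl)-6-(4-hydroxyphenyl)-5,8-dihydroimidazo[1,2-a]pyrazin-3(2H)-one (C2 and C8 configurationally labile; drawn without descriptors) | O=C1C(Cc2ccc(O)cc2)N=C2C(Cc3ccccc3)N=C(c3ccc(O)cc3)CN12 | intermediate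
14 | coelenterazine, 8-benzyl-2-(4-hydroxybenzyl)-6-(4-hydroxyphenyl)imidazo[1,2-a]pyrazin-3(7H)-one | O=c1c(Cc2ccc(O)cc2)nc2c(Cc3ccccc3)[nH]c(-c3ccc(O)cc3)cn1-2 | target

## Step count and risks

Total steps: 9. Longest linear sequence: 7 steps (5 → 14, steps 3 to 9); the dipeptide branch contributes steps 1 and 2.

**Step 7 (key step).**
- Most likely failure: the closure stalls at the persilylated diamide. An amide nitrogen is a weak nucleophile and an amide carbonyl a weak electrophile, and the saturated tyrosine residue lacks the conformational bias of dehydro or α,α-disubstituted substrates. Prolonged heating then invites attack of N1 on the carbamate carbonyl or thermal loss of the tert-butyl carbamate.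
- Fallback: raise the electrophilicity of C8a while forming the same bond. It sets out from 3, the only intermediate with a single amide carbonyl, and returns at 11.
  - Lawesson's reagent (THF, 50 °C) thionates that amide to give the thioamide ester Boc-L-Phe-ψ[CS–NH]-L-Tyr-OMe F1.
  - LiOH gives the corresponding thioamide acid F2.
  - EDC/HOBt coupling with 8, which runs through a thiazol-5(4H)-one and scrambles the tyrosine centre, gives the thioamide analogue of 9 F3.
  - Methyl iodide without base (so the phenols are not alkylated) gives the S-methyl thioimidate F4. Warming this with NaOAc/AcOH lets N4 displace methanethiol at C8a and close the imidazolone to 11.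

**Step 9.**
- Most likely failure: over-oxidation. The product and its 4-hydroxybenzyl group are themselves hydride donors, so further dehydrogenation at the C2 benzylic position and oxidation of the phenols compete once the local oxidant concentration is high.
- Fallback: use the over-oxidation deliberately. It sets out from 13 and returns at 14. Excess MnO2 (EtOH/Et2O, rt) takes 13 through to (Z)-dehydrocoelenterazine F5, a stable, isolable compound. NaBH4 (MeOH, 0 °C, Ar) then delivers hydride to the arylidene system and gives 14, a reduction established for this dehydro compound.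

**Step 8.**
- Most likely failure: hydrolytic opening of the acyl amidine of the imidazolone in strong aqueous acid before N7 closes onto C6; tert-butylation of the phenols and intermolecular imine formation are lesser risks.
- Fallback: separate the two unmaskings so that strong acid and water are never present together. It sets out from 11 and returns at 13. PPTS in acetone/H2O hydrolyses only the labile 4-hydroxyphenyl ketal to give the N-Boc keto imidazolone F6. Anhydrous HCl in dioxane then removes the carbamate to give 12 as its salt, and NaOAc in degassed MeOH closes the ring to 13.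

**Step 4.**
- Most likely failure: slow, incomplete ketalisation of a ketone deactivated by the para-hydroxy group and the α-amido substituent, with the carbamate oxygen adding to the activated ketone and benzyl being lost on forcing.
- Fallback: a nitrogen protecting group with no N–H and no participating alkoxy group, which allows harsher ketalisation. It sets out from 5 and returns at 8. N-Carbethoxyphthalimide and Na2CO3 (THF/H2O) give 2-[2-(4-hydroxyphenyl)-2-oxoethyl]isoindoline-1,3-dione F7. Ethylene glycol, triethyl orthoformate and TsOH·H2O in refluxing toluene give the phthalimido ketal F8. Hydrazine hydrate in EtOH releases 8.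

## Further compounds

F1 | step 7 | methyl N-(tert-butoxycarbonyl)-L-thiophenylalanyl-L-tyrosinate (thioamide ester) | CC(C)(C)OC(=O)N[C@@H](Cc1ccccc1)C(=S)N[C@@H](Cc1ccc(O)cc1)C(=O)OC
F2 | step 7 | N-(tert-butoxycarbonyl)-L-thiophenylalanyl-L-tyrosine (thioamide acid) | CC(C)(C)OC(=O)N[C@@H](Cc1ccccc1)C(=S)N[C@@H](Cc1ccc(O)cc1)C(=O)O
F3 | step 7 | thioamide analogue of 9 (tyrosine centre scrambled, drawn without descriptor) | CC(C)(C)OC(=O)N[C@@H](Cc1ccccc1)C(=S)NC(Cc1ccc(O)cc1)C(=O)NCC1(c2ccc(O)cc2)OCCO1
F4 | step 7 | S-methyl thioimidate of F3 | CC(C)(C)OC(=O)N[C@@H](Cc1ccccc1)C(SC)=NC(Cc1ccc(O)cc1)C(=O)NCC1(c2ccc(O)cc2)OCCO1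
F5 | step 9 | (Z)-dehydrocoelenterazine, 8-benzyl-2-(4-hydroxybenzylidene)-6-(4-hydroxyphenyl)imidazo[1,2-a]pyrazin-3(2H)-one | O=C1/C(=C/c2ccc(O)cc2)N=C2C(Cc3ccccc3)=NC(c3ccc(O)cc3)=CN12
F6 | step 8 | tert-butyl N-[(1S)-1-{4-(4-hydroxybenzyl)-1-[2-(4-hydroxyphenyl)-2-oxoethyl]-5-oxo-4,5-dihydro-1H-imidazol-2-yl}-2-phenylethyl]carbamate | CC(C)(C)OC(=O)N[C@@H](Cc1ccccc1)C1=NC(Cc2ccc(O)cc2)C(=O)N1CC(=O)c1ccc(O)cc1
F7 | step 4 | 2-[2-(4-hydroxyphenyl)-2-oxoethyl]isoindoline-1,3-dione | O=C(CN1C(=O)c2ccccc2C1=O)c1ccc(O)cc1
F8 | step 4 | 2-{[2-(4-hydroxyphenyl)-1,3-dioxolan-2-yl]methyl}isoindoline-1,3-dione | O=C1c2ccccc2C(=O)N1CC1(c2ccc(O)cc2)OCCO1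
A1 | alternative 1 | cis-8-benzyl-3-benzyloxy-2-(4-benzyloxybenzyl)-6-(4-benzyloxyphenyl)-5,6,7,8-tetrahydroimidazo[1,2-a]pyrazine | N1[C@H](c2ccc(OCc3ccccc3)cc2)Cn2c(nc(Cc3ccc(OCc4ccccc4)cc3)c2OCc2ccccc2)[C@@H]1Cc1ccccc1
A2 | alternative 1 | 2-[5-benzyloxy-4-(4-benzyloxybenzyl)-1H-imidazol-1-yl]-1-(4-benzyloxyphenyl)ethan-1-amine | N[C@H](c1ccc(OCc2ccccc2)cc1)Cn1cnc(Cc2ccc(OCc3ccccc3)cc2)c1OCc1ccccc1
A3 | alternative 1 | phenylacetaldehyde | O=CCc1ccccc1
A4 | alternative 2 | coelenterazine bis(aryl acetate) | O=c1c(Cc2ccc(OC(C)=O)cc2)nc2c(Cc3ccccc3)[nH]c(-c3ccc(OC(C)=O)cc3)cn1-2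
A5 | alternative 2 | 1-[(2S)-3-(4-acetoxyphenyl)-2-azidopropanoyl]-5-(4-acetoxyphenyl)-3-benzylpyrazin-2(1H)-one | CC(=O)Oc1ccc(C[C@H](N=[N+]=[N-])C(=O)n2cc(-c3ccc(OC(C)=O)cc3)nc(Cc3ccccc3)c2=O)cc1
A6 | alternative 3 | 8-benzyl-3-(tert-butylamino)-2-(4-hydroxybenzyl)-6-(4-hydroxyphenyl)imidazo[1,2-a]pyrazine | CC(C)(C)Nc1c(Cc2ccc(O)cc2)nc2c(Cc3ccccc3)nc(-c3ccc(O)cc3)cn12
A7 | alternative 3 | coelenteramine, 4-(5-amino-6-benzylpyrazin-2-yl)phenol | Nc1ncc(-c2ccc(O)cc2)nc1Cc1ccccc1
A8 | alternative 3 | 4-hydroxyphenylacetaldehyde | O=CCc1ccc(O)cc1
A9 | alternative 3 | tert-butyl isocyanide | [C-]#[N+]C(C)(C)C
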